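If you are about to turn the settings of this flask, ask first at what level its target stops rising.

    solid substrate ⇌ dissolved substrate, rate k1*(cs1 - [dissolved substrate]) while solid is left; crystals form when [dissolved substrate] > cs1 (cs1 = 0.0072 mM, k1 = 1.5 s⁻¹)
    dissolved substrate + reagent → target (k2 = 3800 M⁻¹ s⁻¹)
    dissolved substrate + target → side product (k3 = 4000 M⁻¹ s⁻¹)
    gas ⇌ reagent, rate k4*(csat - [reagent]) (k4 = 0.36 s⁻¹, csat = 0.077 mM)
    2 reagent → self-condensation product (k5 = 26000 M⁻¹ s⁻¹)
    reagent ⇌ dormant form (K6 = 68, k6 = 0.22 s⁻¹)

solid substrate 0.20 mM; gas 0.077 mM (held); time 80 s

1. target at 80 s, in percent of the solid substrate charged
2. concentration of dissolved substrate in solution at 80 s, in percent of saturation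

My own reckoning starts with the reagent, which levels off where the crossing from the gas balances self-condensation, which takes two reagent at each turn, and the forward step to the dormant form, at 0.0182 mM. Target is made at k2 times dissolved substrate times reagent and used at k3 times dissolved substrate times target, so the dissolved substrate cancels from the balance. With equal constants, target would level off at the reagent level, and that symmetric case is the zero of the scale. The real selectivity factor, 0.950, shifts it to the ceiling, the reagent level times that factor, 0.0173 mM, or 8.63% of the charge. Near the ceiling, dissolved substrate stands at 91.6% of saturation, which gives a time constant of 37.9 s for the approach, and so 7.59%.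

Now the settings. More time buys little, for 87.9% of the ceiling is reached at the asked time. The ceiling in mM has no charge in it, so at the same reading time, while solid is left, the percentage goes inversely with the solid charged. Dissolution outruns the loss, 1.5 s⁻¹ against 0.138 s⁻¹, so halving its coefficient gives about 7.40%.

The forecast gave 7.5% (6.8% to 8.2%) and 92% (90% to 94%), reasoning that “the target approaches a ceiling close to the reagent level”.

The flask gives 7.63% and 92.0%; the settings rank solid substrate (2.3 points), then time (0.68 points), and half the coefficient gives 7.47%. At 80.0 s dissolved substrate goes to target 1.1 times as fast as to side product. The ceiling over the target then standing is 1.13, which is that same ratio of rates reckoned from the ceiling. For the neighbour flask read at 20 s, same amounts, the ceiling and time constant give 3.54%, and that flask gave 3.49%.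

The numbers of this flask stand for no real mixture; what happens was integrated by code.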